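**Plan**

1. Rings: A = benzoyl arene, B = tetra-oxygenated arene, C = 2H-pyran on B, D = 2H-pyran on A, E = seven-membered lactone. Retrosynthetic cuts, in order: the lactone C(=O)–O bond of ring E; the diaryl ether O–C bond on ring A; then, in the chromene formed by rings B and C, the C4–C4a bond.
2. That C4–C4a bond is traced back by a 1,2-shift to a C4–C8a bond, i.e. to a spiro 2,5-dihydrofuran on a cyclohexa-2,5-dienone, which comes from 2,5-bis(allyloxy)benzoquinone and lithiated 3-methylbuta-1,2-diene.
3. Forward: quinone → allenyl para-quinol → spiro 2,5-dihydrofuran → ring expansion with aromatisation of ring B (ring C arises here). Ring A is made separately (formylation, ring D by enal annulation, prenyl by iodination and Stille coupling). The halves are joined by SNAr, then oxidation, deallylation and lactonisation (ring E last).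
4. Enabling feature: in ring B the carbon bearing the pyran oxygen (C8a) is para to the carbon bearing the diaryl ether oxygen (C6), and the other two oxygens sit on C5 and C8. Ring B is therefore a masked C2-symmetric 2,5-dialkoxy-1,4-benzoquinone in which C8a is a carbonyl carbon and its neighbour C4a carries hydrogen. C4 can be bonded first to C8a (five-membered ring O1–C2–C3=C4–C8a) and then shifted to C4a.
5. Stereochemistry: the target has no stereocentre; both pyran alkenes are cis by ring constraint. The single stereocentre of 3 and of 4 is racemic and is erased in step 4.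

Key step: step 4

Remark: 5-fluorobenzene-1,3-diol, 3-methylbuta-1,2-diene and tributyl(3-methylbut-2-en-1-yl)stannane are taken as purchasable; allyl ethers are chosen as the only protecting group because all three can be removed together under neutral conditions at the end.

**Route**

Step 1
Reactants: 1 2,5-dihydroxy-1,4-benzoquinone
Product: 2 2,5-bis(allyloxy)-1,4-benzoquinone
Conditions: allyl alcohol (solvent), BF3·OEt2 (0.3 equiv), 60 °C
Reagents that add atoms: allyl alcohol, C=CCO
Why: The two C–OH carbons of the hydroxyquinone are vinylogous carboxylic acid carbons, so acid-catalysed addition–elimination of the alcohol (vinylogous Fischer esterification) should give the C2-symmetric diether as the only product.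

Step 2
Reactants: 2 2,5-bis(allyloxy)-1,4-benzoquinone
Product: 3 rac-4-hydroxy-4-(3-methylbuta-1,2-dien-1-yl)-2,5-bis(allyloxy)cyclohexa-2,5-dien-1-one
Conditions: 3-methylbuta-1,2-diene, n-BuLi, THF, –78 °C; then added to 2 (1.05 equiv of the lithium reagent), THF, –78 °C; aq. NH4Cl
Reagents that add atoms: 3-methylbuta-1,2-diene, C=C=C(C)C
Why: Organolithium reagents add 1,2 to 2,5-dialkoxybenzoquinones, whose two carbonyl groups are equivalent by symmetry, and the dimethylallenyl anion is expected to react at its lithiated carbon (attack through the dimethyl-substituted end would have to build a quaternary centre), giving the allenyl para-quinol as a racemate whose stereocentre is erased in step 4.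

Step 3
Reactants: 3 rac-4-hydroxy-4-(3-methylbuta-1,2-dien-1-yl)-2,5-bis(allyloxy)cyclohexa-2,5-dien-1-one
Product: 4 rac-6,9-bis(allyloxy)-2,2-dimethyl-1-oxaspiro[4.5]deca-3,6,9-trien-8-one
Conditions: AgNO3 (20 mol %), CaCO3, acetone–H2O, rt, dark
Reagents that add atoms: none
Why: Monovalent silver activates the allene for 5-endo attack of the tertiary quinol hydroxyl on the dimethyl-substituted terminus (cycloisomerisation of an α-hydroxyallene to a 2,5-dihydrofuran), and the buffered neutral medium should leave the acid-sensitive dienone untouched.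

Step 4
Reactants: 4 rac-6,9-bis(allyloxy)-2,2-dimethyl-1-oxaspiro[4.5]deca-3,6,9-trien-8-one
Product: 6 5,8-bis(allyloxy)-2,2-dimethyl-2H-chromen-6-ol, via arenium ion 5 (not isolated)
Conditions: CF3CO2H (3 equiv), anhydrous CH2Cl2, 0 °C → rt
Reagents that add atoms: none
Why: Protonation of the C8 carbonyl of 4 gives an oxypentadienyl cation with charge at C6 and C10; the sp2 carbon C4 of the spiro 2,5-dihydrofuran then shifts suprafacially from the spiro carbon C5 to C10, which turns the five-membered ring O1–C2–C3=C4–C5 into the six-membered 2H-pyran O1–C2–C3=C4–C10–C5 and leaves the charge on C5 as the O1-stabilised arenium ion 5, and loss of the C10 proton aromatises ring B. The closest known reaction type is the acid-promoted dienone–phenol rearrangement of spirocyclohexadienones, including the ring expansion of 1-oxaspiro[4.5]deca-6,9-dien-8-ones to chroman-6-ols. No ring is closed by cyclisation: ring C arises by ring expansion through a 1,2-shift to a cationic centre. No stereocentre is formed, and the racemic spiro centre is destroyed. The step needs carbon and not oxygen to migrate, which is secured because only the carbon shift leaves an oxocarbenium ion (O1=C5) and an alkenyl group migrates readily; it needs C10 and not C6 as terminus, which is secured because C6 carries an allyloxy group and no hydrogen, so a shift there is reversible and unproductive. Should the allylic O1–C2 bond ionise first, the resulting para-quinol can only undergo the same alkenyl shift to C10 and then re-close O1–C2 on the new ortho hydroxyl, so this path should also end at 6.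

Step 5
Reactants: 7 5-fluorobenzene-1,3-diol
Product: 9 2-fluoro-4,6-dihydroxybenzaldehyde, via aryl iminium chloride 8 (not isolated)
Conditions: POCl3, DMF, MeCN, –15 °C → rt; then H2O, 50 °C
Reagents that add atoms: N,N-dimethylformamide, CN(C)C=O; water, O
Why: Vilsmeier–Haack formylation of a resorcinol takes place para to one hydroxyl and ortho to the other (here the carbon next to fluorine) and not between the two hydroxyls, and the iminium salt is hydrolysed to the aldehyde on warming with water.

Step 6
Reactants: 9 2-fluoro-4,6-dihydroxybenzaldehyde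
Product: 11 7-fluoro-5-hydroxy-2,2-dimethyl-2H-chromene-6-carbaldehyde, via ortho-quinone methide 10 (not isolated)
Conditions: 3-methylbut-2-enal, ethylenediammonium diacetate (10 mol %), toluene, 110 °C
Reagents that add atoms: 3-methylbut-2-enal, CC(C)=CC=O
Why: Knoevenagel-type condensation at the ring carbon between the two hydroxyls gives an ortho-quinone methide whose oxa-6π electrocyclisation closes ring D on the non-chelated para hydroxyl, the regiochemistry established for 2,4-dihydroxybenzaldehydes.

Step 7
Reactants: 11 7-fluoro-5-hydroxy-2,2-dimethyl-2H-chromene-6-carbaldehyde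
Product: 12 7-fluoro-5-hydroxy-8-iodo-2,2-dimethyl-2H-chromene-6-carbaldehyde
Conditions: N-iodosuccinimide, MeCN, 0 °C → rt, dark
Reagents that add atoms: N-iodosuccinimide, O=C1CCC(=O)N1I
Why: Electrophilic aromatic iodination should go to C8, the only free ring position, which is para to the chelated hydroxyl and ortho to the pyran oxygen.

Step 8
Reactants: 12 7-fluoro-5-hydroxy-8-iodo-2,2-dimethyl-2H-chromene-6-carbaldehyde
Product: 13 7-fluoro-5-hydroxy-2,2-dimethyl-8-(3-methylbut-2-en-1-yl)-2H-chromene-6-carbaldehyde
Conditions: tributyl(3-methylbut-2-en-1-yl)stannane, Pd(PPh3)4 (5 mol %), DMF, 80 °C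
Reagents that add atoms: tributyl(3-methylbut-2-en-1-yl)stannane, CC(C)=CC[Sn](CCCC)(CCCC)CCCC
Why: Stille coupling of the aryl iodide with the prenylstannane should deliver the linear prenyl group, and the aryl fluoride, the aldehyde and the chelated phenol are inert to zerovalent palladium under these conditions.

Step 9
Reactants: 13 7-fluoro-5-hydroxy-2,2-dimethyl-8-(3-methylbut-2-en-1-yl)-2H-chromene-6-carbaldehyde
Product: 14 5-(allyloxy)-7-fluoro-2,2-dimethyl-8-(3-methylbut-2-en-1-yl)-2H-chromene-6-carbaldehyde
Conditions: allyl bromide, K2CO3, DMF, 40 °C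
Reagents that add atoms: allyl bromide, C=CCBr
Why: Williamson etherification masks the chelated phenol, whose phenoxide would otherwise deactivate the formyl group for the substitution in step 10, with the same group that is used on ring B.

Step 10
Reactants: 6 5,8-bis(allyloxy)-2,2-dimethyl-2H-chromen-6-ol; 14 5-(allyloxy)-7-fluoro-2,2-dimethyl-8-(3-methylbut-2-en-1-yl)-2H-chromene-6-carbaldehyde
Product: 15 5-(allyloxy)-7-{[5,8-bis(allyloxy)-2,2-dimethyl-2H-chromen-6-yl]oxy}-2,2-dimethyl-8-(3-methylbut-2-en-1-yl)-2H-chromene-6-carbaldehyde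
Conditions: Cs2CO3, DMSO (degassed), 100 °C, argon
Reagents that add atoms: none
Why: Nucleophilic aromatic substitution (addition–elimination) of the fluoride ortho to the formyl group by the single free phenoxide of 6 should form the diaryl ether, since both oxygen substituents of 14 are meta to the fluorine-bearing carbon and do not oppose the Meisenheimer adduct.

Step 11
Reactants: 15 5-(allyloxy)-7-{[5,8-bis(allyloxy)-2,2-dimethyl-2H-chromen-6-yl]oxy}-2,2-dimethyl-8-(3-methylbut-2-en-1-yl)-2H-chromene-6-carbaldehyde
Product: 16 5-(allyloxy)-7-{[5,8-bis(allyloxy)-2,2-dimethyl-2H-chromen-6-yl]oxy}-2,2-dimethyl-8-(3-methylbut-2-en-1-yl)-2H-chromene-6-carboxylic acid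
Conditions: NaClO2, NaH2PO4, 2-methylbut-2-ene (large excess), t-BuOH–THF–H2O, 0 °C → rt
Reagents that add atoms: sodium chlorite, [Na+].[O-]Cl=O
Why: Pinnick oxidation converts the hindered aryl aldehyde into the acid under buffered conditions, the excess alkene scavenger protecting the prenyl, allyl and chromene double bonds and the electron-rich ring B from hypochlorous acid.

Step 12
Reactants: 16 5-(allyloxy)-7-{[5,8-bis(allyloxy)-2,2-dimethyl-2H-chromen-6-yl]oxy}-2,2-dimethyl-8-(3-methylbut-2-en-1-yl)-2H-chromene-6-carboxylic acid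
Product: 17 7-[(5,8-dihydroxy-2,2-dimethyl-2H-chromen-6-yl)oxy]-5-hydroxy-2,2-dimethyl-8-(3-methylbut-2-en-1-yl)-2H-chromene-6-carboxylic acid
Conditions: Pd(PPh3)4 (5 mol %), morpholine, degassed THF, rt, argon; aq. citric acid work-up, crude product kept under argon
Reagents that add atoms: none
Why: In this Tsuji–Trost deallylation zerovalent palladium ionises the three unhindered allyl aryl ethers to π-allyl complexes that morpholine traps, whereas the tertiary ring-bound allylic C–O bonds of the two chromenes and the C-prenyl group should not react.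

Step 13
Reactants: 17 7-[(5,8-dihydroxy-2,2-dimethyl-2H-chromen-6-yl)oxy]-5-hydroxy-2,2-dimethyl-8-(3-methylbut-2-en-1-yl)-2H-chromene-6-carboxylic acid
Product: 18 garcinisidone C
Conditions: DCC, DMAP (5 mol %), CH2Cl2 (0.002 M), 0 °C → rt, argon
Reagents that add atoms: none
Why: In this carbodiimide lactonisation (Steglich type) only the C5 hydroxyl of the ring-B chromene, ortho to the diaryl ether oxygen, can reach the activated acid, so ring E should close there while the C8 hydroxyl and the chelated hydroxyl of ring A stay free.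

**Compound list**

1 | 2,5-dihydroxy-1,4-benzoquinone | O=C1C=C(O)C(=O)C=C1O | starting material
2 | 2,5-bis(allyloxy)-1,4-benzoquinone | O=C1C=C(OCC=C)C(=O)C=C1OCC=C | intermediate
3 | rac-4-hydroxy-4-(3-methylbuta-1,2-dien-1-yl)-2,5-bis(allyloxy)cyclohexa-2,5-dien-1-one | O=C1C=C(OCC=C)C(O)(C=C=C(C)C)C=C1OCC=C | intermediate
4 | rac-6,9-bis(allyloxy)-2,2-dimethyl-1-oxaspiro[4.5]deca-3,6,9-trien-8-one | O=C1C=C(OCC=C)C2(C=CC(C)(C)O2)C=C1OCC=C | intermediate
5 | 5,8-bis(allyloxy)-6-hydroxy-2,2-dimethyl-2H,4aH-chromen-1-ium trifluoroacetate (arenium ion, formed in the flask) | OC1=C(OCC=C)C2C=CC(C)(C)[O+]=C2C(OCC=C)=C1.[O-]C(=O)C(F)(F)F | intermediate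
6 | 5,8-bis(allyloxy)-2,2-dimethyl-2H-chromen-6-ol | Oc1cc(OCC=C)c2OC(C)(C)C=Cc2c1OCC=C | intermediate
7 | 5-fluorobenzene-1,3-diol | Oc1cc(O)cc(F)c1 | starting material
8 | [(2-fluoro-4,6-dihydroxyphenyl)methylidene]dimethylammonium chloride (formed in the flask) | C[N+](C)=Cc1c(O)cc(O)cc1F.[Cl-] | intermediate
9 | 2-fluoro-4,6-dihydroxybenzaldehyde | O=Cc1c(O)cc(O)cc1F | intermediate
10 | 6-fluoro-2-hydroxy-3-(3-methylbut-2-en-1-ylidene)-4-oxocyclohexa-1,5-diene-1-carbaldehyde (ortho-quinone methide, formed in the flask) | O=CC1=C(O)C(=CC=C(C)C)C(=O)C=C1F | intermediate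
11 | 7-fluoro-5-hydroxy-2,2-dimethyl-2H-chromene-6-carbaldehyde | O=Cc1c(F)cc2OC(C)(C)C=Cc2c1O | intermediate
12 | 7-fluoro-5-hydroxy-8-iodo-2,2-dimethyl-2H-chromene-6-carbaldehyde | O=Cc1c(F)c(I)c2OC(C)(C)C=Cc2c1O | intermediate
13 | 7-fluoro-5-hydroxy-2,2-dimethyl-8-(3-methylbut-2-en-1-yl)-2H-chromene-6-carbaldehyde | O=Cc1c(F)c(CC=C(C)C)c2OC(C)(C)C=Cc2c1O | intermediate
14 | 5-(allyloxy)-7-fluoro-2,2-dimethyl-8-(3-methylbut-2-en-1-yl)-2H-chromene-6-carbaldehyde | O=Cc1c(F)c(CC=C(C)C)c2OC(C)(C)C=Cc2c1OCC=C | intermediate
15 | 5-(allyloxy)-7-{[5,8-bis(allyloxy)-2,2-dimethyl-2H-chromen-6-yl]oxy}-2,2-dimethyl-8-(3-methylbut-2-en-1-yl)-2H-chromene-6-carbaldehyde | O=Cc1c(Oc3cc(OCC=C)c4OC(C)(C)C=Cc4c3OCC=C)c(CC=C(C)C)c2OC(C)(C)C=Cc2c1OCC=C | intermediate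
16 | 5-(allyloxy)-7-{[5,8-bis(allyloxy)-2,2-dimethyl-2H-chromen-6-yl]oxy}-2,2-dimethyl-8-(3-methylbut-2-en-1-yl)-2H-chromene-6-carboxylic acid | O=C(O)c1c(Oc3cc(OCC=C)c4OC(C)(C)C=Cc4c3OCC=C)c(CC=C(C)C)c2OC(C)(C)C=Cc2c1OCC=C | intermediate
17 | 7-[(5,8-dihydroxy-2,2-dimethyl-2H-chromen-6-yl)oxy]-5-hydroxy-2,2-dimethyl-8-(3-methylbut-2-en-1-yl)-2H-chromene-6-carboxylic acid | O=C(O)c1c(Oc3cc(O)c4OC(C)(C)C=Cc4c3O)c(CC=C(C)C)c2OC(C)(C)C=Cc2c1O | intermediate
18 | garcinisidone C | CC(C)=CCc1c2c(c(O)c3c1Oc1cc(O)c4c(c1OC3=O)C=CC(C)(C)O4)C=CC(C)(C)O2 | target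

**Step count and risks**

Total step count: 13. Longest linear sequence: 9 steps (7 → 18, steps 5 to 13); the ring-B branch 1 → 6 takes 4 steps.

Steps most likely to fail:

Step 4 (key step). The cation may be diverted before the alkenyl shift, by hydrolysis of the enol ethers with adventitious water, by a charge-accelerated Claisen shift of an allyl group, or by oligomerisation of the electron-rich phenol as it forms. The fallback sets out from 2 and returns at 6 without any ring expansion. Reduction of 2 with aqueous Na2S2O4 should give 2,5-bis(allyloxy)benzene-1,4-diol F1. Condensation of F1 with one equivalent of 3-methylbut-2-enal (PhB(OH)2, AcOH, toluene, reflux; ortho-selective condensation through the cyclic phenylboronate, then oxa-6π electrocyclisation) should give 6, because the two hydroxyls of F1 are equivalent and each has one free ortho position.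

Step 10. Addition to a fluoride flanked by a formyl and a prenyl group may be slow on a ring whose formyl group is weakened by two oxygen donors, and the phenoxide of 6 may be lost to aerial oxidation at the temperature needed. The fallback replaces addition–elimination by a copper-catalysed Ullmann-type coupling; it sets out from 6 and returns at 15. The bromide partner is built from purchasable 5-bromobenzene-1,3-diol by the operations of steps 5 to 9:
- Vilsmeier–Haack formylation through [(2-bromo-4,6-dihydroxyphenyl)methylidene]dimethylammonium chloride F2 (not isolated) to 2-bromo-4,6-dihydroxybenzaldehyde F3.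
- Annulation with 3-methylbut-2-enal through the ortho-quinone methide 6-bromo-2-hydroxy-3-(3-methylbut-2-en-1-ylidene)-4-oxocyclohexa-1,5-diene-1-carbaldehyde F4 (not isolated) to 7-bromo-5-hydroxy-2,2-dimethyl-2H-chromene-6-carbaldehyde F5.
- Iodination with N-iodosuccinimide to 7-bromo-5-hydroxy-8-iodo-2,2-dimethyl-2H-chromene-6-carbaldehyde F6.
- Stille coupling at 60 °C, selective for the C–I bond, to 7-bromo-5-hydroxy-2,2-dimethyl-8-(3-methylbut-2-en-1-yl)-2H-chromene-6-carbaldehyde F7.
- Allylation to 5-(allyloxy)-7-bromo-2,2-dimethyl-8-(3-methylbut-2-en-1-yl)-2H-chromene-6-carbaldehyde F8.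

Coupling of 6 with F8 (CuI, i.e. copper monoiodide, 10 mol %, picolinic acid, K3PO4, DMSO, 90 °C) should then give 15.

Step 2. The ambident allenyl anion may attack through its dimethyl-substituted end (propargyl product), and electron transfer to the quinone or a second addition may compete. The fallback sets out from 2 and returns at 4, replacing steps 2 and 3. Addition of the dilithio derivative of 2-methylbut-3-yn-2-ol (n-BuLi, 2 equiv, THF, –78 °C) to one carbonyl of 2 should give rac-4-hydroxy-4-(3-hydroxy-3-methylbut-1-yn-1-yl)-2,5-bis(allyloxy)cyclohexa-2,5-dien-1-one F9. Semi-hydrogenation (H2, Lindlar catalyst, that is Pd on CaCO3 poisoned with Pb(OAc)2, quinoline, EtOAc, stopped after one equivalent) should give rac-4-hydroxy-4-[(Z)-3-hydroxy-3-methylbut-1-en-1-yl]-2,5-bis(allyloxy)cyclohexa-2,5-dien-1-one F10. Cyclodehydration of F10 (PPTS, CH2Cl2, rt; ionisation of the tertiary allylic alcohol and capture by the quinol hydroxyl) should give 4.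

**Further compounds**

F1 | step 4 | 2,5-bis(allyloxy)benzene-1,4-diol | Oc1cc(OCC=C)c(O)cc1OCC=C
F2 | step 10 | [(2-bromo-4,6-dihydroxyphenyl)methylidene]dimethylammonium chloride | C[N+](C)=Cc1c(O)cc(O)cc1Br.[Cl-]
F3 | step 10 | 2-bromo-4,6-dihydroxybenzaldehyde | O=Cc1c(O)cc(O)cc1Br
F4 | step 10 | 6-bromo-2-hydroxy-3-(3-methylbut-2-en-1-ylidene)-4-oxocyclohexa-1,5-diene-1-carbaldehyde | O=CC1=C(O)C(=CC=C(C)C)C(=O)C=C1Br
F5 | step 10 | 7-bromo-5-hydroxy-2,2-dimethyl-2H-chromene-6-carbaldehyde | O=Cc1c(Br)cc2OC(C)(C)C=Cc2c1O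
F6 | step 10 | 7-bromo-5-hydroxy-8-iodo-2,2-dimethyl-2H-chromene-6-carbaldehyde | O=Cc1c(Br)c(I)c2OC(C)(C)C=Cc2c1O
F7 | step 10 | 7-bromo-5-hydroxy-2,2-dimethyl-8-(3-methylbut-2-en-1-yl)-2H-chromene-6-carbaldehyde | O=Cc1c(Br)c(CC=C(C)C)c2OC(C)(C)C=Cc2c1O
F8 | step 10 | 5-(allyloxy)-7-bromo-2,2-dimethyl-8-(3-methylbut-2-en-1-yl)-2H-chromene-6-carbaldehyde | O=Cc1c(Br)c(CC=C(C)C)c2OC(C)(C)C=Cc2c1OCC=C
F9 | step 2 | rac-4-hydroxy-4-(3-hydroxy-3-methylbut-1-yn-1-yl)-2,5-bis(allyloxy)cyclohexa-2,5-dien-1-one | O=C1C=C(OCC=C)C(O)(C#CC(C)(C)O)C=C1OCC=C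
F10 | step 2 | rac-4-hydroxy-4-[(Z)-3-hydroxy-3-methylbut-1-en-1-yl]-2,5-bis(allyloxy)cyclohexa-2,5-dien-1-one | O=C1C=C(OCC=C)C(O)(/C=C\C(C)(C)O)C=C1OCC=C
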